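The readings were generated by integration on assumed constants, noise included.

I had no rate constants for this flask, only two runs, and I had to decide whether the loading of G or the stopping time was the thing to watch for which species led. The plan was 0.1 mol% of G, with ochre stopped at 8.0 min and blue at 12 min.

| flask | L | X | E | G | remark | time |
|---|---|---|---|---|---|---|
| Tuesday's | 0.13 M | 0.13 M | 3 equiv | 0.067 mol% | run made earlier |  |
| Wednesday's | 0.13 M | 0.13 M | 3 equiv | 0.15 mol% | run made earlier |  |
| ochre | 0.13 M | 0.13 M | 3.00 equiv | 0.1 mol% |  | 8.0 min |
| blue | 0.13 M | 0.13 M | 3.00 equiv | 0.1 mol% |  | 12 min |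

| run | time / min | X / % | D / % | L / % | Q / % |
|---|---|---|---|---|---|
| Tuesday's | 2.50 | 45.1 | 7.3 | 40.5 | 4.0 |
| Tuesday's | 5.00 | 42.4 | 18.3 | 31.3 | 8.9 |
| Tuesday's | 8.00 | 33.7 | 24.4 | 24.0 | 13.0 |
| Tuesday's | 10.0 | 31.7 | 34.0 | 17.6 | 17.9 |
| Wednesday's | 2.50 | 46.7 | 8.7 | 41.0 | 3.7 |
| Wednesday's | 5.00 | 43.1 | 15.8 | 31.7 | 8.3 |
| Wednesday's | 8.00 | 36.6 | 28.0 | 24.5 | 15.4 |
| Wednesday's | 10.0 | 32.1 | 32.1 | 17.3 | 18.9 |

(standard deviation of a reading: 1 percentage point)

1. which of these there is most of at the end, counted by the substrate in it, ochre (Q / X / L / D)
2. which of these there is most of at the end, counted by the substrate in it, blue (Q / X / L / D)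
3. how much there is at the end of the one of these that leads, in percent of the L and X together charged: ochre
4. how much there is at the end of the one of these that leads, in percent of the L and X together charged: blue

- G is single-handed; L and X are mirror images of each other, charged as a racemate, each of them at the stated concentration
- given per volume of solution although it is solid: E
- the numbers in the tables scatter by 1 percentage point (one standard deviation)
- at the start none of E is in solution

The runs gave me what I needed. Tuesday's L and D summed to 51.6 % at the last reading and Wednesday's to 49.4 %, so I paired L with D and X with Q. This was a kinetic resolution, with Tuesday's D ahead of its Q at that reading.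

D equals the charged share of L minus what remains of L, so in a racemate reacting this way D meets X when L and X together have fallen to half of the charge, at any selectivity factor. Wednesday's G was about twice Tuesday's, yet the conversions at the last reading were alike. The mean of the two runs was 25.6 % at 5.00 min and 51.5 % at 10.0 min, twice as much in twice the time, so I read the pace as steady.

One division gave the crossing time, the time at which this steady pace brings conversion to half of the charge and D overtakes X: 9.72 min. Ochre stops 1.72 min before it, so I expected X to lead there. Blue stops 2.28 min after it, so I expected D to lead. I kept the loading and let the clock make the choice.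

The forecast named X for ochre at 35.5 % (range 33.5 % to 37.5 %) and D for blue at 38 % (range 35.5 % to 41 %), using a selectivity factor of about 2.4. Its ground was: “The rate is therefore set by E dissolving, not by the catalyst”.

Ochre gave X in the lead at 35.6 %, and blue gave D at 38.0 %, both inside the forecast's ranges.

    Z + G + L → G + D (k = 8600 L² mol⁻² s⁻¹)
    Z + G + X → G + Q (k = 3800 L² mol⁻² s⁻¹)
    E ⇌ Z, rate k3*(cs3 - [Z]) while solid is left; crystals form when [Z] > cs3 (solubility = 0.100 M, k = 0.00230 s⁻¹)

In blue at 12.0 min, dissolved Z stood at 0.00312 M, far below its solubility of 0.10 M. The crossing time put blue's conversion at 61.7 %, and blue held 61.4 % as D and Q.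

For ochre read at 5.0 min, the crossing time gives a conversion of 25.7 %, short of half by a wide margin, so X should lead. The computed flask holds X at 41.5 % and D at 17.2 %.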